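The slow thing to watch here was a leak: in the earlier runs part of the G charged ended up as neither G nor Z, and a selectivity factor for that leak can be read off the runs, with their scatter.

all flasks: J 200 mM (held)

| charge | G | X | remark | time |
|---|---|---|---|---|
| gamma | 0.47 M | 12 mol% | run made earlier |  |
| theta | 0.70 M | 12 mol% | run made earlier |  |
| epsilon | 0.94 M | 6 mol% | run made earlier |  |
| flask | 0.94 M | 12 mol% |  | 5.0 min |

| run | time / min | Z / % | G / % |
|---|---|---|---|
| gamma | 0.417 | 10.5 | 86.8 |
| gamma | 1.00 | 32.0 | 59.9 |
| gamma | 2.00 | 57.1 | 30.0 |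
| gamma | 5.00 | 81.1 | 1.6 |
| theta | 1.33 | 42.8 | 50.7 |
| theta | 2.50 | 66.8 | 20.7 |
| theta | 4.00 | 81.1 | 4.9 |
| theta | 5.00 | 83.8 | 1.8 |
| epsilon | 0.417 | 11.2 | 87.2 |
| epsilon | 1.00 | 24.8 | 70.2 |
| epsilon | 2.00 | 45.7 | 43.2 |
| epsilon | 5.00 | 77.0 | 3.0 |

(each reading ± 1 percentage point)

* amount of Z at 5.0 min, in percent of the G charged
* concentration of D in solution at 5.0 min, in percent of saturation

- at the start none of J is in solution
- D is what J becomes in solution

I took the loss ratio, missing G per Z at the last reading. Gamma and epsilon were charged with the same c(X), 56.4 mM, at different c(G), and gave 0.213 and 0.260; I assumed that c(G) did not matter and kept their mean, 0.237, as the reference loss ratio. The flask was charged with twice that c(X). If each X kept working, the ratio in the flask halves to 0.118. If X paired off idle, with working X growing as the root of the charge, it falls to 0.168. With G left as in theta's last reading, these give Z of 87.8% and 84.1%. Theta's ratio, 0.172, puts the exponent on c(X) at 0.802, a reading with the scatter of the runs, between the 0.5 of the paired version and the 1 of the other, so I reckoned 0.136 and Z of 86.5% for the flask.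

The forecast said 84% of Z, a little lower than mine, and 85% of saturation for D, judging that selectivity “seems to improve with more G and more X”.

    J ⇌ D, rate k1*(csat - [D]) (kL = 0.0430 s⁻¹)
    G + D + X → X + Z (k = 2.50 M⁻² s⁻¹)
    G + D → E (k = 0.0170 M⁻¹ s⁻¹)
    2 X ⇌ L (K = 18.0 M⁻¹, k = 0.370 M⁻¹ s⁻¹)

The flask gave 86.0% of Z, and D at 93.9% of saturation, above the forecast. At 5.00 min, 61.2% of the catalyst in the flask stood as L. E per Z in the flask was 0.148, so going round once more with 0.237 gives the exponent 0.678, less than my first. For the neighbour flask with 30 mol% of X, that exponent gives a ratio of 0.0794 and, if I count the G as converted, Z of 92.6%. That neighbour flask gave 92.0%, with E at 7.91% and G at 0.094%.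

(The numbers in the tables are simulated from invented constants.)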